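**Plan**

1. Daucane numbering is used: C1 = quaternary C–Me ring-fusion carbon, C2/C3 = CH2, C4 = C(OH)(i-Pr), C5 = ring-fusion CH, C6 = ester carbinol, C7=C8(Me), C9 = carbinol, C10 = CH2. The retrosynthesis cuts, in order: the vanillate C6–O bond; the C6–O and C9–O bonds together (singlet oxygen on a C6=C7–C8=C9 diene); the C4–C5 bond; the C1–C2 bond; the seven-membered ring into 2,5-dimethylfuran plus a three-carbon oxyallyl unit.
2. Forward: the seven-membered ring arises first by a dearomatising (4+3) cycloaddition and is opened to the symmetric 3,6-dimethylcyclohepta-2,6-dienone; the C2–C4 chain is joined by a desymmetrising conjugate addition; the five-membered ring is closed last by insertion of a C5 carbenoid into the C4–H bond; diene formation, dioxygenation and esterification finish the route.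
3. Enabling feature: C5 is the only enolisable α-carbon of the enone and lies between the C6 carbonyl and quaternary C1, so a C5 carbenoid has no β-hydrogen; the tertiary C4–H bond, activated by its silyloxy oxygen, sits exactly 1,5 to C5.
4. Stereochemistry: C4 from a Sharpless kinetic resolution, carried through the insertion with retention; C1 from the chiral copper catalyst; C5 by base equilibration to the trans ring fusion; C6 and C9 together from suprafacial [4+2] addition of singlet oxygen to the α-face.

Key step: step 8

Assumption: racemic 4-methylpent-1-en-3-ol (8) is taken as a commercial material, and the phosphoramidite antipode in step 6 is the one that gives the (S) quaternary centre of 12.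

**Route**

Step 1
Reactants: 1 2,5-dimethylfuran; 2 1,1,3-trichloropropan-2-one
Product: 4 1,5-dimethyl-8-oxabicyclo[3.2.1]oct-6-en-3-one (meso), via dichloro cycloadduct 3 (not isolated)
Conditions: Et3N, CF3CH2OH, 0 °C to rt; then Zn–Cu couple, NH4Cl, MeOH, rt
Reagents that add atoms: none
Why: Dearomatising (4+3) cycloaddition of the furan with the chloro-oxyallyl cation formed from 2 by base in the ionising alcohol, followed by reductive dechlorination; the cis-bridged adduct is meso and carries both ring methyls.

Step 2
Reactants: 4 1,5-dimethyl-8-oxabicyclo[3.2.1]oct-6-en-3-one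
Product: 5 1,5-dimethyl-8-oxabicyclo[3.2.1]octan-3-one (meso)
Conditions: H2 (1 atm), Pd/C, EtOAc, rt
Reagents that add atoms: none
Why: Heterogeneous catalytic hydrogenation of the strained disubstituted alkene, which removes the unsaturation that would otherwise lead to a tropone in step 3.

Step 3
Reactants: 5 1,5-dimethyl-8-oxabicyclo[3.2.1]octan-3-one
Product: 7 3,6-dimethylcyclohepta-2,6-dien-1-one, via hydroxy enone 6 (not isolated)
Conditions: p-TsOH·H2O (10 mol%), toluene, reflux, azeotropic removal of water
Reagents that add atoms: none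
Why: Acid-promoted β-elimination of the bridging oxygen (β to the ketone) opens the oxa-bridge to 6, whose tertiary β-hydroxyl then dehydrates into conjugation, which should give the achiral cross-conjugated dienone with two homotopic β-carbons.

Step 4
Reactants: 8 rac-4-methylpent-1-en-3-ol
Product: 9 (S)-4-methylpent-1-en-3-ol
Conditions: Ti(OiPr)4 (10 mol%), D-(−)-diisopropyl tartrate (15 mol%), t-BuOOH (0.6 equiv), 4 Å molecular sieves, CH2Cl2, −20 °C
Reagents that add atoms: none
Why: Sharpless kinetic resolution: with the D-tartrate the (R)-alcohol is epoxidised fast, so the (S)-alcohol, which carries the future C4 configuration, should be recovered in high enantiomeric purity.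

Step 5
Reactants: 9 (S)-4-methylpent-1-en-3-ol
Product: 10 (S)-triethyl[(4-methylpent-1-en-3-yl)oxy]silane
Conditions: Et3SiCl, imidazole, CH2Cl2, 0 °C to rt
Reagents that add atoms: chlorotriethylsilane, CC[Si](Cl)(CC)CC
Why: Standard silylation of a secondary alcohol; the triethylsilyl ether tolerates the organometallic steps, activates the adjacent C–H bond for insertion, blocks O–H insertion and can later be cleaved from a tertiary centre.

Step 6
Reactants: 10 (S)-triethyl[(4-methylpent-1-en-3-yl)oxy]silane; 7 3,6-dimethylcyclohepta-2,6-dien-1-one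
Product: 12 (S)-3,6-dimethyl-6-[(R)-4-methyl-3-(triethylsilyloxy)pentyl]cyclohept-2-en-1-one, via alkylzirconocene 11 (not isolated)
Conditions: Cp2Zr(H)Cl (1.0 equiv), CH2Cl2, rt; then 7 (1.3 equiv), CuCl (10 mol%), chiral BINOL-derived phosphoramidite (10 mol%), AgNTf2 (11 mol%), Et2O, rt; aq. NH4Cl
Reagents that add atoms: none
Why: Hydrozirconation places Zr on the terminal carbon, and copper-catalysed asymmetric conjugate addition of the alkylzirconocene to one of the two homotopic β-methyl enone carbons (a desymmetrisation) creates quaternary C1 under ligand control, the enolate formed protecting the product from a second addition.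

Step 7
Reactants: 12 (S)-3,6-dimethyl-6-[(R)-4-methyl-3-(triethylsilyloxy)pentyl]cyclohept-2-en-1-one
Product: 14 (S)-7-diazo-3,6-dimethyl-6-[(R)-4-methyl-3-(triethylsilyloxy)pentyl]cyclohept-2-en-1-one, via trifluoroacetyl ketone 13 (not isolated)
Conditions: LiN(SiMe3)2, THF, −78 °C; CF3CO2CH2CF3; aq. NH4Cl work-up; then MsN3, Et3N, H2O, MeCN, rt
Reagents that add atoms: methanesulfonyl azide, CS(=O)(=O)N=[N+]=[N-]
Why: Detrifluoroacetylative (Regitz-type) diazo transfer: kinetic deprotonation can only occur at C5, because the other α-carbon is the enone CH, so the diazo group should be placed regiospecifically between the carbonyl and quaternary C1.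

Step 8
Reactants: 14 (S)-7-diazo-3,6-dimethyl-6-[(R)-4-methyl-3-(triethylsilyloxy)pentyl]cyclohept-2-en-1-one
Product: 15 cis-fused 4β-(triethylsilyloxy)-5β-H-dauc-7-en-6-one
Conditions: Rh2(OAc)4 (1 mol%), CH2Cl2, 40 °C, slow addition of 14
Reagents that add atoms: none
Why: Rh2(OAc)4 decomposes the α'-diazo enone to an electrophilic divalent-rhodium carbenoid at C5, which inserts through a three-centre, hydride-transfer-like transition state into the tertiary C4–H bond; the closest known reaction type is the intramolecular 1,5 C–H insertion of α-diazo ketones that gives cyclopentanes. The five-membered ring (C1–C2–C3–C4–C5) is closed in the 1,5-insertion mode, and the seven-membered ring is not involved. C4 becomes the fully substituted carbinol carbon with retention of configuration, so it keeps the configuration fixed in 9; C5 should form mainly cis-fused because the tether reaches the carbenoid from its own face, and it is corrected in step 9. Site selectivity is needed over the C3 methylene (1,4), the isopropyl methine (1,6) and the ring C–H bonds, and is secured because the C4–H bond is tertiary, oxygen-activated and the only activated bond at the 1,5 distance. Quaternary C1 leaves the carbenoid no β-hydrogen, so a 1,2-hydride shift cannot compete, and the silyl ether excludes O–H insertion.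

Step 9
Reactants: 15 cis-fused 4β-(triethylsilyloxy)-5β-H-dauc-7-en-6-one
Product: 16 trans-fused 4β-(triethylsilyloxy)dauc-7-en-6-one (1β-methyl and 5α-H)
Conditions: NaOMe (0.2 equiv), MeOH, 0 °C to rt
Reagents that add atoms: none
Why: Base-mediated epimerisation through the C5 enolate under thermodynamic control, in a protic medium so that reprotonation outruns β-elimination of the silyloxy group; with C1 and C4 fixed, the cis-fused isomer holds the isopropyl group syn to C6 on the concave face whereas the trans-fused isomer has only the oxygen substituent syn to C6, so the equilibrium should favour the trans ring fusion.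

Step 10
Reactants: 16 trans-fused 4β-(triethylsilyloxy)dauc-7-en-6-one
Product: 17 4β-(triethylsilyloxy)dauca-6,8-dien-6-yl trifluoromethanesulfonate
Conditions: Tf2O, 2,6-di-tert-butyl-4-methylpyridine, CH2Cl2, 0 °C to rt
Reagents that add atoms: trifluoromethanesulfonic anhydride, O=S(=O)(OS(=O)(=O)C(F)(F)F)C(F)(F)F
Why: Thermodynamic dienyl triflate formation: O-triflation of the enone and loss of the γ ring proton at C9 should give the through-conjugated C6=C7–C8=C9 triflate, while the hindered C5 methine is not deprotonated.

Step 11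
Reactants: 17 4β-(triethylsilyloxy)dauca-6,8-dien-6-yl trifluoromethanesulfonate
Product: 18 4β-(triethylsilyloxy)dauca-6,8-diene
Conditions: Pd(OAc)2 (5 mol%), PPh3 (10 mol%), n-Bu3N, HCO2H, DMF, 60 °C
Reagents that add atoms: none
Why: Palladium-catalysed formate reduction of an alkenyl triflate (oxidative addition, formate exchange, decarboxylation, C–H reductive elimination) replaces the triflate by hydrogen without moving the double bonds.

Step 12
Reactants: 18 4β-(triethylsilyloxy)dauca-6,8-diene
Product: 20 4β-(triethylsilyloxy)dauc-7-ene-6α,9α-diol, via endoperoxide 19 (not isolated)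
Conditions: O2, tetraphenylporphyrin (cat.), visible light, CH2Cl2, −30 °C; then Zn dust, AcOH, rt
Reagents that add atoms: oxygen, O=O
Why: [4+2] cycloaddition of singlet oxygen to the cyclohepta-1,3-diene is suprafacial, so C6–O and C9–O are cis, and should occur on the α-face away from the angular methyl and the C4 silyloxy group; zinc then cleaves the O–O bond reductively.

Step 13
Reactants: 20 4β-(triethylsilyloxy)dauc-7-ene-6α,9α-diol
Product: 21 4β,9α-bis(triethylsilyloxy)dauc-7-en-6α-ol
Conditions: Et3SiCl (1.05 equiv), imidazole, CH2Cl2, −40 to 0 °C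
Reagents that add atoms: chlorotriethylsilane, CC[Si](Cl)(CC)CC
Why: Site-selective silylation: the C9 hydroxyl next to a CH2 should react much faster than the C6 hydroxyl, which is buried between the ring fusion and the C4 substituents.

Step 14
Reactants: 22 vanillic acid (4-hydroxy-3-methoxybenzoic acid)
Product: 24 4-(tert-butyldimethylsilyloxy)-3-methoxybenzoic acid, via silyl ester 23 (not isolated)
Conditions: t-BuMe2SiCl (2.2 equiv), imidazole, DMF, rt; then AcOH (cat.), THF, H2O, rt
Reagents that add atoms: tert-butylchlorodimethylsilane, CC(C)(C)[Si](C)(C)Cl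
Why: Bis-silylation followed by selective hydrolysis of the labile silyl ester leaves the phenol protected and the acid free.

Step 15
Reactants: 24 4-(tert-butyldimethylsilyloxy)-3-methoxybenzoic acid; 21 4β,9α-bis(triethylsilyloxy)dauc-7-en-6α-ol
Product: 26 4β,9α-bis(triethylsilyloxy)dauc-7-en-6α-yl 4-(tert-butyldimethylsilyloxy)-3-methoxybenzoate, via mixed anhydride 25 (not isolated)
Conditions: 2,4,6-trichlorobenzoyl chloride, Et3N, THF, rt; then 21, DMAP, toluene, 60 °C
Reagents that add atoms: none
Why: Yamaguchi esterification: DMAP-mediated acyl transfer from the mixed anhydride to the only free hydroxyl (C6), with retention at C6.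

Step 16
Reactants: 26 4β,9α-bis(triethylsilyloxy)dauc-7-en-6α-yl 4-(tert-butyldimethylsilyloxy)-3-methoxybenzoate
Product: 27 4β,9α-dihydroxydauc-7-en-6α-yl 4-hydroxy-3-methoxybenzoate (CNP0189996.2)
Conditions: HF·pyridine, pyridine, THF, 0 °C to rt
Reagents that add atoms: none
Why: Fluoride-mediated cleavage of the aryl silyl ether and both triethylsilyl ethers under buffered conditions that should leave the allylic ester, the tertiary alcohol and the trisubstituted alkene untouched.

**Compound list**

1 | 2,5-dimethylfuran | Cc1ccc(C)o1 | starting material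
2 | 1,1,3-trichloropropan-2-one | ClCC(=O)C(Cl)Cl | starting material
3 | 2,4-dichloro-1,5-dimethyl-8-oxabicyclo[3.2.1]oct-6-en-3-one (chloride epimers; not isolated) | C[C@@]12C=C[C@@](C)(O1)C(Cl)C(=O)C2Cl | intermediate
4 | 1,5-dimethyl-8-oxabicyclo[3.2.1]oct-6-en-3-one (meso) | C[C@@]12C=C[C@@](C)(O1)CC(=O)C2 | intermediate
5 | 1,5-dimethyl-8-oxabicyclo[3.2.1]octan-3-one (meso) | C[C@@]12CC[C@@](C)(O1)CC(=O)C2 | intermediate
6 | 6-hydroxy-3,6-dimethylcyclohept-2-en-1-one (racemic; not isolated) | CC1=CC(=O)CC(C)(O)CC1 | intermediate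
7 | 3,6-dimethylcyclohepta-2,6-dien-1-one | O=C1C=C(C)CCC(C)=C1 | intermediate
8 | rac-4-methylpent-1-en-3-ol | C=CC(O)C(C)C | starting material
9 | (S)-4-methylpent-1-en-3-ol | C=C[C@@H](O)C(C)C | intermediate
10 | (S)-triethyl[(4-methylpent-1-en-3-yl)oxy]silane | C=C[C@@H](O[Si](CC)(CC)CC)C(C)C | intermediate
11 | chlorobis(cyclopentadienyl)[(R)-4-methyl-3-(triethylsilyloxy)pentyl]zirconium (not isolated) | Cl[Zr](C1C=CC=C1)(C1C=CC=C1)CC[C@@H](O[Si](CC)(CC)CC)C(C)C | intermediate
12 | (S)-3,6-dimethyl-6-[(R)-4-methyl-3-(triethylsilyloxy)pentyl]cyclohept-2-en-1-one | O=C1C=C(C)CC[C@@](C)(CC[C@@H](O[Si](CC)(CC)CC)C(C)C)C1 | intermediate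
13 | 7-trifluoroacetyl derivative of 12 (C7 epimers or enol; not isolated) | O=C1C=C(C)CC[C@@](C)(CC[C@@H](O[Si](CC)(CC)CC)C(C)C)C1C(=O)C(F)(F)F | intermediate
14 | (S)-7-diazo-3,6-dimethyl-6-[(R)-4-methyl-3-(triethylsilyloxy)pentyl]cyclohept-2-en-1-one | O=C1C=C(C)CC[C@@](C)(CC[C@@H](O[Si](CC)(CC)CC)C(C)C)C1=[N+]=[N-] | intermediate
15 | cis-fused 4β-(triethylsilyloxy)-5β-H-dauc-7-en-6-one (1β-methyl, 4α-isopropyl) | O=C1C=C(C)CC[C@@]2(C)CC[C@@](O[Si](CC)(CC)CC)(C(C)C)[C@@H]12 | intermediate
16 | trans-fused 4β-(triethylsilyloxy)dauc-7-en-6-one (1β-methyl, 4α-isopropyl, 5α-H) | O=C1C=C(C)CC[C@@]2(C)CC[C@@](O[Si](CC)(CC)CC)(C(C)C)[C@H]12 | intermediate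
17 | 4β-(triethylsilyloxy)dauca-6,8-dien-6-yl trifluoromethanesulfonate | O=S(=O)(OC1=CC(C)=CC[C@@]2(C)CC[C@@](O[Si](CC)(CC)CC)(C(C)C)[C@H]12)C(F)(F)F | intermediate
18 | 4β-(triethylsilyloxy)dauca-6,8-diene | C1=CC(C)=CC[C@@]2(C)CC[C@@](O[Si](CC)(CC)CC)(C(C)C)[C@H]12 | intermediate
19 | 6α,9α-epidioxy-4β-(triethylsilyloxy)dauc-7-ene (not isolated) | O1O[C@H]2C=C(C)[C@@H]1C[C@@]3(C)CC[C@@](O[Si](CC)(CC)CC)(C(C)C)[C@H]23 | intermediate
20 | 4β-(triethylsilyloxy)dauc-7-ene-6α,9α-diol | O[C@H]1C=C(C)[C@@H](O)C[C@@]2(C)CC[C@@](O[Si](CC)(CC)CC)(C(C)C)[C@H]12 | intermediate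
21 | 4β,9α-bis(triethylsilyloxy)dauc-7-en-6α-ol | O[C@H]1C=C(C)[C@@H](O[Si](CC)(CC)CC)C[C@@]2(C)CC[C@@](O[Si](CC)(CC)CC)(C(C)C)[C@H]12 | intermediate
22 | vanillic acid (4-hydroxy-3-methoxybenzoic acid) | COc1cc(C(=O)O)ccc1O | starting material
23 | tert-butyldimethylsilyl 4-(tert-butyldimethylsilyloxy)-3-methoxybenzoate (not isolated) | COc1cc(C(=O)O[Si](C)(C)C(C)(C)C)ccc1O[Si](C)(C)C(C)(C)C | intermediate
24 | 4-(tert-butyldimethylsilyloxy)-3-methoxybenzoic acid | COc1cc(C(=O)O)ccc1O[Si](C)(C)C(C)(C)C | intermediate
25 | 4-(tert-butyldimethylsilyloxy)-3-methoxybenzoic 2,4,6-trichlorobenzoic anhydride (not isolated) | COc1cc(C(=O)OC(=O)c2c(Cl)cc(Cl)cc2Cl)ccc1O[Si](C)(C)C(C)(C)C | intermediate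
26 | 4β,9α-bis(triethylsilyloxy)dauc-7-en-6α-yl 4-(tert-butyldimethylsilyloxy)-3-methoxybenzoate | COc1cc(C(=O)O[C@H]2C=C(C)[C@@H](O[Si](CC)(CC)CC)C[C@@]3(C)CC[C@@](O[Si](CC)(CC)CC)(C(C)C)[C@H]23)ccc1O[Si](C)(C)C(C)(C)C | intermediate
27 | 4β,9α-dihydroxydauc-7-en-6α-yl 4-hydroxy-3-methoxybenzoate (CNP0189996.2; 1R,4R,5S,6S,9S) | COc1cc(C(=O)O[C@H]2C=C(C)[C@@H](O)C[C@@]3(C)CC[C@@](O)(C(C)C)[C@H]23)ccc1O | target

**Totals**

Total step count: 16. Longest linear sequence: 13 steps (steps 1, 2, 3, 6, 7, 8, 9, 10, 11, 12, 13, 15, 16).

**Steps most likely to fail**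

Step 8. The crowded tertiary C4–H bond, flanked by isopropyl and the silyl ether, may react too slowly. Insertion at the isopropyl methine, oxonium-ylide formation at the silyl ether oxygen, Wolff ring contraction or carbene dimerisation could then take over. The fallback closes the same bond by an aldol reaction. It sets out from 14: aqueous HBr in THF at 0 °C should replace the diazo group by bromide and remove the silyl ether, giving the α'-bromo hydroxy enone F1. Oxidation with the triacetoxy periodinane (DMP) gives the bromo diketone F2. SmI2 (THF, −78 °C) should then generate the C5 samarium enolate regiospecifically, and this adds to the isopropyl ketone (Reformatsky-type aldol, 5-(enolexo)-exo-trig). The aldol mixture is equilibrated with catalytic KOt-Bu in t-BuOH (retro-aldol/aldol and C5 enolisation) towards the hydrogen-bonded trans-fused β-hydroxy enone F3. Silylation of F3 (Et3SiOTf, 2,6-lutidine) comes back to the route at 16. In this variant C4 is set by thermodynamic control and not by retention, which is why it is the reserve.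

Step 9. The equilibration may give an unfavourable cis/trans ratio, or the C5 enolate may expel the β-silyloxy group or deconjugate the enone. The fallback uses the free tertiary alcohol as an internal hydrogen-bond anchor. It sets out from 15: HF·pyridine removes the silyl group to give the cis-fused hydroxy enone F4. With DBU in CH2Cl2, F4 should epimerise at C5 to the trans-fused hydroxy enone F3 (the compound of the preceding fallback), which is stabilised by an O–H···O=C6 hydrogen bond that is possible only when the C4 hydroxyl and C6 are cis on the cyclopentane. Resilylation (Et3SiOTf, 2,6-lutidine) comes back to the route at 16.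

Step 12. Facial selectivity of the singlet-oxygen cycloaddition may be poor (β-face attack would give the 6β,9β-diol), or the ene reaction at the C8 methyl may compete.

Further compounds
F1 | step 8 | (6S)-7-bromo-6-[(R)-3-hydroxy-4-methylpentyl]-3,6-dimethylcyclohept-2-en-1-one (bromide epimers) | O=C1C=C(C)CC[C@@](C)(CC[C@@H](O)C(C)C)C1Br
F2 | step 8 | 7-bromo-3,6-dimethyl-6-(4-methyl-3-oxopentyl)cyclohept-2-en-1-one (quaternary centre as in 12; bromide epimers) | O=C1C=C(C)CC[C@@](C)(CCC(=O)C(C)C)C1Br
F3 | step 8 | trans-fused 4β-hydroxydauc-7-en-6-one (16 without its silyl group) | O=C1C=C(C)CC[C@@]2(C)CC[C@@](O)(C(C)C)[C@H]12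
F4 | step 9 | cis-fused 4β-hydroxy-5β-H-dauc-7-en-6-one (15 without its silyl group) | O=C1C=C(C)CC[C@@]2(C)CC[C@@](O)(C(C)C)[C@@H]12
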